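**Retrosynthetic overview**

1. The target 26 comes from ester 25 by acid: the acetonide and silyl ether fall, and O6 closes the γ-lactone on C12. 25 comes from the 8-oxo compound 20 by hydride addition and acylation of O8.
2. The ten-membered carbocycle of 20 comes from the eight-membered oxocine 19 (ring atoms O, C8, C9, C10, C1, C2, C3, C4) by a Claisen ring expansion: the ring O–C4 bond breaks and C6–C7 forms.
3. Enabling feature: C8(=O)–C7–C6–C5=C4 is a γ,δ-unsaturated ketone retron; O6 and O15 lie cis across C4=C5 and can be tied in a seven-membered acetonide; the cis C1=C10 alkene fits inside the small ring.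
4. 19 comes from selenide 17 (selenoxide elimination), built from tertiary alcohol 8 and ynone 14 by oxa-Michael addition, ring-closing metathesis and Wittig methylenation. 8 comes from a Shi epoxide (C4 is the only stereocentre made by catalysis).
5. Ring order: dioxepine, then oxocine, then cyclodecadiene (ring expansion), then γ-lactone. The side chain comes from the (R)-Roche ester.

Key step: step 11

Remark: atoms are cited in germacrane numbering (ring C1–C10, O6 lactone oxygen, O8 ester oxygen, C11–C13 acrylate unit, C14 ring methyl, C15 hydroxymethyl). The target is read as (6R,7R,8S,2′R) with C1=C10 cis and C4=C5 trans within the ring.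

**Route**

Step 1
Reactants: 1 but-3-en-1-ylmagnesium bromide; 2 dimethyl but-2-ynedioate
Product: 4 dimethyl (2Z)-2-(but-3-en-1-yl)but-2-enedioate, via but-3-enylcopper 3 (not isolated)
Conditions: CuBr·SMe2 (1.05 equiv), THF, −40 °C; then 2, −78 °C; aq. NH4Cl at −78 °C
Reagents that add atoms: none
Why: Syn-carbocupration of the ynedioate and protonation at −78 °C, before the alkenylcopper can isomerise, should give the cis diester, which places the two future CH2O arms cis.

Step 2
Reactants: 4 dimethyl (2Z)-2-(but-3-en-1-yl)but-2-enedioate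
Product: 5 (2Z)-2-(but-3-en-1-yl)but-2-ene-1,4-diol
Conditions: iBu2AlH (4.5 equiv), CH2Cl2, −78 → 0 °C; aq. KNaC4H4O6
Reagents that add atoms: none
Why: Exhaustive 1,2-reduction of both conjugated esters by the aluminium hydride keeps the alkene and its Z geometry.

Step 3
Reactants: 5 (2Z)-2-(but-3-en-1-yl)but-2-ene-1,4-diol
Product: 6 5-(but-3-en-1-yl)-2,2-dimethyl-4,7-dihydro-1,3-dioxepine
Conditions: 2,2-dimethoxypropane, TsOH·H2O (1 mol %), benzene, reflux with removal of MeOH
Reagents that add atoms: 2,2-dimethoxypropane, COC(C)(C)OC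
Why: Acid-catalysed transacetalisation closes the seven-membered acetonide, which is possible only because the two hydroxymethyl groups are cis.

Step 4
Reactants: 6 5-(but-3-en-1-yl)-2,2-dimethyl-4,7-dihydro-1,3-dioxepine
Product: 7 (1S,7R)-1-(but-3-en-1-yl)-4,4-dimethyl-3,5,8-trioxabicyclo[5.1.0]octane
Conditions: D-fructose-derived Shi ketone (30 mol %), Oxone (2KHSO5·KHSO4·K2SO4), K2CO3, Bu4NHSO4, MeCN–CH2(OMe)2 / aq. Na2B4O7–Na2(EDTA) buffer (pH 10.5), 0 °C
Reagents that add atoms: potassium peroxymonosulfate (active part of Oxone), [K+].[O-]S(=O)(=O)OO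
Why: Shi asymmetric epoxidation through a spiro dioxirane transition state should oxidise the trisubstituted ring alkene in preference to the vinyl group and, with the D-fructose-derived ketone, from the face that gives the (1S,7R)-epoxide, which sets C4.

Step 5
Reactants: 7 (1S,7R)-1-(but-3-en-1-yl)-4,4-dimethyl-3,5,8-trioxabicyclo[5.1.0]octane
Product: 8 (5S,6S)-5-(but-3-en-1-yl)-2,2-dimethyl-6-(phenylselanyl)-1,3-dioxepan-5-ol
Conditions: PhSeSePh (0.55 equiv), NaBH4, EtOH, 0 → 23 °C
Reagents that add atoms: diphenyl diselenide, c1ccc(cc1)[Se][Se]c1ccccc1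
Why: Benzeneselenolate made in situ opens the epoxide by SN2 attack at the secondary carbon (inversion at C5), so the tertiary C4–O bond and its configuration stay untouched and the selenide serves as a masked C5=C6 enol ether.

Step 6
Reactants: 9 3-chloro-2-methylprop-1-ene; 10 ethynylmagnesium bromide
Product: 11 2-methylpent-1-en-4-yne
Conditions: CuCl (5 mol %), THF, 0 → 40 °C
Reagents that add atoms: none
Why: Copper-catalysed allyl–alkynyl coupling of the alkynyl Grignard reagent with the allylic chloride gives the skipped enyne.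

Step 7
Reactants: 11 2-methylpent-1-en-4-yne; 12 dimethyl oxalate
Product: 14 methyl 6-methyl-2-oxohept-6-en-3-ynoate, via lithium acetylide 13 (not isolated)
Conditions: n-BuLi, THF, −78 °C; then added to 12 (3 equiv), THF, −78 °C; aq. NH4Cl
Reagents that add atoms: none
Why: Acylation of the lithium acetylide by excess oxalate diester at −78 °C stops at the alkynyl α-keto ester because the tetrahedral adduct survives until work-up.

Step 8
Reactants: 8 (5S,6S)-5-(but-3-en-1-yl)-2,2-dimethyl-6-(phenylselanyl)-1,3-dioxepan-5-ol; 14 methyl 6-methyl-2-oxohept-6-en-3-ynoate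
Product: 15 methyl (3E)-4-{[(5S,6S)-5-(but-3-en-1-yl)-2,2-dimethyl-6-(phenylselanyl)-1,3-dioxepan-5-yl]oxy}-6-methyl-2-oxohepta-3,6-dienoate
Conditions: DABCO (20 mol %), CH2Cl2, 0 → 23 °C
Reagents that add atoms: none
Why: Amine-catalysed oxa-Michael addition of the tertiary alcohol to the ynone should equilibrate to the (E)-β-alkoxy enone with the acyl group trans to oxygen, as in β-alkoxy crotonates, which fixes the enol ether geometry needed in step 11.

Step 9
Reactants: 15 methyl (3E)-4-{[(5S,6S)-5-(but-3-en-1-yl)-2,2-dimethyl-6-(phenylselanyl)-1,3-dioxepan-5-yl]oxy}-6-methyl-2-oxohepta-3,6-dienoate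
Product: 16 methyl (3E)-3-[(6S,7S,11Z)-3,3,11-trimethyl-6-(phenylselanyl)-2,4,8-trioxaspiro[6.7]tetradec-11-en-9-ylidene]-2-oxopropanoate
Conditions: second-generation Grubbs catalyst (10 mol %), CH2Cl2 (2 mM), 40 °C
Reagents that add atoms: none
Why: Ring-closing metathesis between the vinyl and the 1,1-disubstituted alkene is helped by the quaternary C4 and can give only the cis C1=C10 alkene in an eight-membered ring, while the push–pull enone is inert to the ruthenium carbene.

Step 10
Reactants: 16 methyl (3E)-3-[(6S,7S,11Z)-3,3,11-trimethyl-6-(phenylselanyl)-2,4,8-trioxaspiro[6.7]tetradec-11-en-9-ylidene]-2-oxopropanoate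
Product: 17 methyl (3E)-2-methylidene-3-[(6S,7S,11Z)-3,3,11-trimethyl-6-(phenylselanyl)-2,4,8-trioxaspiro[6.7]tetradec-11-en-9-ylidene]propanoate
Conditions: Ph3PCH3Br, KN(SiMe3)2, THF, 0 °C; then 16, −78 → 0 °C
Reagents that add atoms: methylenetriphenylphosphorane, C=P(c1ccccc1)(c1ccccc1)c1ccccc1
Why: Wittig methylenation at the more electrophilic ketone of the α-keto ester turns the geometry-controlling acyl group into the C11(=C13H2)–C12 acrylate and locks the C7=C8 geometry in a cross-conjugated dienyl ether, and addition at −78 °C should outrun γ-deprotonation.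

Step 11
Reactants: 17 methyl (3E)-2-methylidene-3-[(6S,7S,11Z)-3,3,11-trimethyl-6-(phenylselanyl)-2,4,8-trioxaspiro[6.7]tetradec-11-en-9-ylidene]propanoate
Product: 20 methyl (1(10)Z,4Z,6R,7S)-6,15-(isopropylidenedioxy)-8-oxogermacra-1(10),4,11(13)-trien-12-oate, via selenoxide 18 (not isolated), via dienyl enol ether 19 (not isolated)
Conditions: mCPBA (1.05 equiv), NaHCO3, CH2Cl2, −78 °C; then pyridine, toluene, 23 → 90 °C
Reagents that add atoms: none
Why: Oxidation at selenium and syn-elimination of PhSeOH (only C6–H is available because C4 is quaternary) unveil the cyclic enol ether 19, whose array C7=C8–O–C4–C5=C6 then undergoes a thermal [3,3]-sigmatropic Claisen shift in which the ring O–C4 bond breaks and the C6–C7 bond forms. The closest known reaction type is the Claisen ring expansion of 2-alkylidene cyclic ethers that carry an alkenyl group at the other α-carbon, combined with in situ generation of the ene partner by selenoxide elimination. The ten-membered carbocycle is closed through this six-centre array with both ene units exocyclic to the oxocine, so the ring grows by two atoms (O leaves it, C5, C6 and C7 enter) and C8 emerges as the ketone. C6 is set by suprafacial transfer of chirality from the C4–O bond across the cis enol ether held in the seven-membered acetonide, and C7 by the (E) geometry of the C7=C8 bond read through a boat-like transition state. The step needs the new C4=C5 bond trans within the large ring and a single transition-state topology: the acetonide keeps C15 and C6 cis on C4=C5, which leaves only the trans-cyclodecene, and the five-atom C9–C3 tether with its cis C1=C10 alkene can bridge the pseudo-equatorial C3 only in the boat. The 6-alkoxy donor and the tertiary carbinol carbon should lower the barrier enough for the shift to outrun [1,5]-hydrogen migration in the dienyl ether.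

Step 12
Reactants: 20 methyl (1(10)Z,4Z,6R,7S)-6,15-(isopropylidenedioxy)-8-oxogermacra-1(10),4,11(13)-trien-12-oate
Product: 21 methyl (1(10)Z,4Z,6R,7R,8S)-8-hydroxy-6,15-(isopropylidenedioxy)germacra-1(10),4,11(13)-trien-12-oate
Conditions: NaBH4, CeCl3·7H2O, MeOH, −78 °C
Reagents that add atoms: none
Why: Luche 1,2-reduction spares the acrylate, and hydride should add to the outer face of the carbonyl, anti to the C6–C7 bond that stands perpendicular to it (attack from the ring periphery), to give the 8S alcohol, whose C8–O bond is antiperiplanar to C7–C11 and so should not lactonise onto C12.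

Step 13
Reactants: 22 methyl (2R)-3-hydroxy-2-methylpropanoate
Product: 23 methyl (2R)-3-[(tert-butyldimethylsilyl)oxy]-2-methylpropanoate
Conditions: TBSCl, imidazole, CH2Cl2, 0 → 23 °C
Reagents that add atoms: tert-butyldimethylsilyl chloride, CC(C)(C)[Si](C)(C)Cl
Why: Silylation of the primary alcohol leaves the purchased stereocentre untouched.

Step 14
Reactants: 23 methyl (2R)-3-[(tert-butyldimethylsilyl)oxy]-2-methylpropanoate
Product: 24 (2R)-3-[(tert-butyldimethylsilyl)oxy]-2-methylpropanoic acid
Conditions: LiOH·H2O, THF/MeOH/H2O, 0 → 23 °C; then 1 M HCl to pH 4 at 0 °C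
Reagents that add atoms: lithium hydroxide, [Li+].[OH-]
Why: Mild saponification gives the acid, and the carboxylate formed protects the α-stereocentre from epimerisation.

Step 15
Reactants: 21 methyl (1(10)Z,4Z,6R,7R,8S)-8-hydroxy-6,15-(isopropylidenedioxy)germacra-1(10),4,11(13)-trien-12-oate; 24 (2R)-3-[(tert-butyldimethylsilyl)oxy]-2-methylpropanoic acid
Product: 25 methyl (1(10)Z,4Z,6R,7R,8S)-8-{[(2R)-3-[(tert-butyldimethylsilyl)oxy]-2-methylpropanoyl]oxy}-6,15-(isopropylidenedioxy)germacra-1(10),4,11(13)-trien-12-oate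
Conditions: DCC, DMAP (0.3 equiv), CH2Cl2, 0 → 23 °C
Reagents that add atoms: none
Why: Steglich esterification acylates the C8 hydroxyl with retention at C8, and the low temperature with substoichiometric DMAP limits epimerisation of the α-branched acid.

Step 16
Reactants: 25 methyl (1(10)Z,4Z,6R,7R,8S)-8-{[(2R)-3-[(tert-butyldimethylsilyl)oxy]-2-methylpropanoyl]oxy}-6,15-(isopropylidenedioxy)germacra-1(10),4,11(13)-trien-12-oate
Product: 26 (1(10)Z,4Z,6R,7R,8S)-15-hydroxy-8-{[(2R)-3-hydroxy-2-methylpropanoyl]oxy}germacra-1(10),4,11(13)-trien-12,6-olide (target)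
Conditions: CSA (10 mol %), MeOH, 0 → 23 °C; then concentrate, PPTS (cat.), CH2Cl2, 23 °C
Reagents that add atoms: none
Why: Acid-catalysed methanolysis removes the acetonide and the silyl ether, and the freed C6 hydroxyl, gauche to the acrylate arm on C7, closes the trans-fused α-methylene γ-lactone by transesterification under acid mild enough to spare the transannularly sensitive 1(10),4-diene.

**Compound list**

1 | but-3-en-1-ylmagnesium bromide | C=CCC[Mg]Br | starting material
2 | dimethyl but-2-ynedioate | COC(=O)C#CC(=O)OC | starting material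
3 | but-3-en-1-ylcopper (MgBr2·SMe2 complex) | C=CCC[Cu] | intermediate
4 | dimethyl (2Z)-2-(but-3-en-1-yl)but-2-enedioate | COC(=O)/C=C(/CCC=C)C(=O)OC | intermediate
5 | (2Z)-2-(but-3-en-1-yl)but-2-ene-1,4-diol | OC/C=C(/CCC=C)CO | intermediate
6 | 5-(but-3-en-1-yl)-2,2-dimethyl-4,7-dihydro-1,3-dioxepine | C=CCCC1=CCOC(C)(C)OC1 | intermediate
7 | (1S,7R)-1-(but-3-en-1-yl)-4,4-dimethyl-3,5,8-trioxabicyclo[5.1.0]octane | C=CCC[C@]12COC(C)(C)OC[C@H]1O2 | intermediate
8 | (5S,6S)-5-(but-3-en-1-yl)-2,2-dimethyl-6-(phenylselanyl)-1,3-dioxepan-5-ol | C=CCC[C@]1(O)COC(C)(C)OC[C@@H]1[Se]c2ccccc2 | intermediate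
9 | 3-chloro-2-methylprop-1-ene | C=C(C)CCl | starting material
10 | ethynylmagnesium bromide | C#C[Mg]Br | starting material
11 | 2-methylpent-1-en-4-yne | C=C(C)CC#C | intermediate
12 | dimethyl oxalate | COC(=O)C(=O)OC | starting material
13 | lithium 4-methylpent-4-en-1-yn-1-ide | [Li]C#CCC(C)=C | intermediate
14 | methyl 6-methyl-2-oxohept-6-en-3-ynoate | COC(=O)C(=O)C#CCC(C)=C | intermediate
15 | methyl (3E)-4-{[(5S,6S)-5-(but-3-en-1-yl)-2,2-dimethyl-6-(phenylselanyl)-1,3-dioxepan-5-yl]oxy}-6-methyl-2-oxohepta-3,6-dienoate | C=CCC[C@]1(O/C(CC(C)=C)=C/C(=O)C(=O)OC)COC(C)(C)OC[C@@H]1[Se]c2ccccc2 | intermediate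
16 | methyl (3E)-3-[(6S,7S,11Z)-3,3,11-trimethyl-6-(phenylselanyl)-2,4,8-trioxaspiro[6.7]tetradec-11-en-9-ylidene]-2-oxopropanoate | COC(=O)C(=O)/C=C1/O[C@@]2(CC/C=C(/C)C1)COC(C)(C)OC[C@@H]2[Se]c3ccccc3 | intermediate
17 | methyl (3E)-2-methylidene-3-[(6S,7S,11Z)-3,3,11-trimethyl-6-(phenylselanyl)-2,4,8-trioxaspiro[6.7]tetradec-11-en-9-ylidene]propanoate | COC(=O)C(=C)/C=C1/O[C@@]2(CC/C=C(/C)C1)COC(C)(C)OC[C@@H]2[Se]c3ccccc3 | intermediate
18 | methyl (3E)-2-methylidene-3-[(6S,7S,11Z)-3,3,11-trimethyl-6-(phenylseleninyl)-2,4,8-trioxaspiro[6.7]tetradec-11-en-9-ylidene]propanoate | COC(=O)C(=C)/C=C1/O[C@@]2(CC/C=C(/C)C1)COC(C)(C)OC[C@@H]2[Se](=O)c3ccccc3 | intermediate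
19 | methyl (3E)-2-methylidene-3-[(7R,11Z)-3,3,11-trimethyl-2,4,8-trioxaspiro[6.7]tetradeca-5,11-dien-9-ylidene]propanoate | COC(=O)C(=C)/C=C1/O[C@@]2(CC/C=C(/C)C1)COC(C)(C)OC=C2 | intermediate
20 | methyl (1(10)Z,4Z,6R,7S)-6,15-(isopropylidenedioxy)-8-oxogermacra-1(10),4,11(13)-trien-12-oate (C4=C5 trans within the ten-membered ring) | C=C(C(=O)OC)[C@H]1[C@@H]2OC(C)(C)OC/C(=C\2)CC/C=C(/C)CC1=O | intermediate
21 | methyl (1(10)Z,4Z,6R,7R,8S)-8-hydroxy-6,15-(isopropylidenedioxy)germacra-1(10),4,11(13)-trien-12-oate | C=C(C(=O)OC)[C@H]1[C@@H]2OC(C)(C)OC/C(=C\2)CC/C=C(/C)C[C@@H]1O | intermediate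
22 | methyl (2R)-3-hydroxy-2-methylpropanoate | C[C@H](CO)C(=O)OC | starting material
23 | methyl (2R)-3-[(tert-butyldimethylsilyl)oxy]-2-methylpropanoate | C[C@H](CO[Si](C)(C)C(C)(C)C)C(=O)OC | intermediate
24 | (2R)-3-[(tert-butyldimethylsilyl)oxy]-2-methylpropanoic acid | C[C@H](CO[Si](C)(C)C(C)(C)C)C(=O)O | intermediate
25 | methyl (1(10)Z,4Z,6R,7R,8S)-8-{[(2R)-3-[(tert-butyldimethylsilyl)oxy]-2-methylpropanoyl]oxy}-6,15-(isopropylidenedioxy)germacra-1(10),4,11(13)-trien-12-oate | C=C(C(=O)OC)[C@H]1[C@@H]2OC(C)(C)OC/C(=C\2)CC/C=C(/C)C[C@@H]1OC(=O)[C@H](C)CO[Si](C)(C)C(C)(C)C | intermediate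
26 | (1(10)Z,4Z,6R,7R,8S)-15-hydroxy-8-{[(2R)-3-hydroxy-2-methylpropanoyl]oxy}germacra-1(10),4,11(13)-trien-12,6-olide | C=C1C(=O)O[C@@H]2/C=C(\CO)CC/C=C(/C)C[C@H](OC(=O)[C@H](C)CO)[C@@H]12 | target

**Step count and risks**

Total: 16 steps. Longest linear sequence: 12 steps (steps 1–5, 8–12, 15 and 16).

Most likely to fail, first: step 11. The cascade may stall at its first stage, because syn-elimination of the selenoxide towards the oxygen-bearing C6 is slow and the benzeneselenenic acid set free can add to the electron-rich dienyl ether before the sigmatropic shift. A chair-like or ionised pathway could also erode control at C7. The fallback sets out from 8 and unveils the enol ether early, where no dienyl ether is present. Oxidation of 8 with H2O2 and pyridine in CH2Cl2 and warming should give (5R)-5-(but-3-en-1-yl)-2,2-dimethyl-4,5-dihydro-1,3-dioxepin-5-ol F1. DABCO-catalysed addition of F1 to 14 should give methyl (3E)-4-{[(5R)-5-(but-3-en-1-yl)-2,2-dimethyl-4,5-dihydro-1,3-dioxepin-5-yl]oxy}-6-methyl-2-oxohepta-3,6-dienoate F2. Ring-closing metathesis with the second-generation Grubbs catalyst should give methyl (3E)-3-[(7R,11Z)-3,3,11-trimethyl-2,4,8-trioxaspiro[6.7]tetradeca-5,11-dien-9-ylidene]-2-oxopropanoate F3. Wittig methylenation of F3 returns to the route at 19, which is then heated in toluene at 80–90 °C, free of selenium species, to give 20.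

Second: step 8. The hindered tertiary hydroxyl may add too slowly, so that base-mediated prototropic isomerisation of the skipped enyne and oligomerisation consume the ynone. The fallback sets out from 8 and builds the enol ether from a lactone. Acylation of 8 with 3-methylbut-2-enoyl chloride, Et3N and DMAP (through isopropenylketene, which delivers the deconjugated ester) should give (5S,6S)-5-(but-3-en-1-yl)-2,2-dimethyl-6-(phenylselanyl)-1,3-dioxepan-5-yl 3-methylbut-3-enoate F4. Ring-closing metathesis should give the lactone (6S,7S,11Z)-3,3,11-trimethyl-6-(phenylselanyl)-2,4,8-trioxaspiro[6.7]tetradec-11-en-9-one F5. Methylenation with the Tebbe reagent Cp2Ti(μ-Cl)(μ-CH2)AlMe2 in THF/pyridine should give (6S,7S,11Z)-3,3,11-trimethyl-9-methylidene-6-(phenylselanyl)-2,4,8-trioxaspiro[6.7]tetradec-11-ene F6. C-acylation of this exocyclic enol ether with methyl chlorooxoacetate and pyridine returns to the route at 16.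

Third: step 12. Facial selectivity of hydride addition may be poor or reversed if the ten-membered ketone reacts through a conformer in which the carbonyl has turned through the ring. The fallback sets out from 20 and accepts the epimeric outcome. Reduction then gives methyl (1(10)Z,4Z,6R,7R,8R)-8-hydroxy-6,15-(isopropylidenedioxy)germacra-1(10),4,11(13)-trien-12-oate F7. Mitsunobu esterification of F7 with acid 24 (PPh3, DIAD, toluene, 0 → 23 °C) installs the side chain with SN2 inversion at C8 and returns to the route at 25.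

**Further compounds**

F1 | step 11 | (5R)-5-(but-3-en-1-yl)-2,2-dimethyl-4,5-dihydro-1,3-dioxepin-5-ol | C=CCC[C@]1(O)COC(C)(C)OC=C1
F2 | step 11 | methyl (3E)-4-{[(5R)-5-(but-3-en-1-yl)-2,2-dimethyl-4,5-dihydro-1,3-dioxepin-5-yl]oxy}-6-methyl-2-oxohepta-3,6-dienoate | C=CCC[C@]1(O/C(CC(C)=C)=C/C(=O)C(=O)OC)COC(C)(C)OC=C1
F3 | step 11 | methyl (3E)-3-[(7R,11Z)-3,3,11-trimethyl-2,4,8-trioxaspiro[6.7]tetradeca-5,11-dien-9-ylidene]-2-oxopropanoate | COC(=O)C(=O)/C=C1/O[C@@]2(CC/C=C(/C)C1)COC(C)(C)OC=C2
F4 | step 8 | (5S,6S)-5-(but-3-en-1-yl)-2,2-dimethyl-6-(phenylselanyl)-1,3-dioxepan-5-yl 3-methylbut-3-enoate | C=CCC[C@]1(OC(=O)CC(C)=C)COC(C)(C)OC[C@@H]1[Se]c2ccccc2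
F5 | step 8 | (6S,7S,11Z)-3,3,11-trimethyl-6-(phenylselanyl)-2,4,8-trioxaspiro[6.7]tetradec-11-en-9-one | O=C1O[C@@]2(CC/C=C(/C)C1)COC(C)(C)OC[C@@H]2[Se]c3ccccc3
F6 | step 8 | (6S,7S,11Z)-3,3,11-trimethyl-9-methylidene-6-(phenylselanyl)-2,4,8-trioxaspiro[6.7]tetradec-11-ene | C=C1O[C@@]2(CC/C=C(/C)C1)COC(C)(C)OC[C@@H]2[Se]c3ccccc3
F7 | step 12 | methyl (1(10)Z,4Z,6R,7R,8R)-8-hydroxy-6,15-(isopropylidenedioxy)germacra-1(10),4,11(13)-trien-12-oate | C=C(C(=O)OC)[C@H]1[C@@H]2OC(C)(C)OC/C(=C\2)CC/C=C(/C)C[C@H]1O
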